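**Retrosynthetic overview**

1. Target ⇐ one cationic cascade on a fully functionalised acyclic C20 chain: C4–C5 bond (ring A), then C9–C10 bond (ring B). C5, C9 and C10 are all set there, and the cascade ends by loss of SiMe3 from C17 to give the 8(17)-alkene.
2. The C4 cation is released from a tertiary C–F bond by a chiral silylium ion pair. It is the cation the terpene cyclase makes by protonating the terminal alkene, but no free acid is present, so the allylsilane terminator survives.
3. Acyclic chain ⇐ homoallylic bromide (C1–C12, C17–C20) + silyl 4-(isobutyryloxy)but-2-ynoate (C13–C16) by syn-carbocupration, which sets the 13Z geometry.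
4. Bromide ⇐ terminal alkyne + Me3SiCH2Cu + oxirane (sets the allylsilane geometry); alkyne ⇐ 7-fluoro-geranyl chloride + a propargyl unit; fluoride ⇐ geranyl chloride.
5. Ring order: no ring before the last step; ring A then ring B in the same operation.

Assumption: the antipode of the IDPi catalyst that leads to the (5R,9R,10R) series is picked in a pilot run (both antipodes are made alike from (R)- or (S)-BINOL); positions are quoted in labdane numbering (C1–C20).

**Step 1**
Reactants: 1 geranyl chloride [(2E)-1-chloro-3,7-dimethylocta-2,6-diene]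
Product: 2 (2E)-1-chloro-7-fluoro-3,7-dimethyloct-2-ene
Conditions: Fe2(C2O4)3·6H2O, NaBH4, F-TEDA-BF4, MeCN/H2O (1:1), 0 °C, 30 min
Reagents that add atoms: F-TEDA-BF4 [1-(chloromethyl)-4-fluoro-1,4-diazoniabicyclo[2.2.2]octane bis(tetrafluoroborate)] F[N+]12CC[N+](CCl)(CC1)CC2.F[B-](F)(F)F.F[B-](F)(F)F
Why: Mukaiyama-type radical hydrofluorination by metal-hydride hydrogen-atom transfer adds H to the electron-rich distal trisubstituted alkene in the Markovnikov sense and the tertiary radical is fluorinated faster than it can cyclise, while the alkene next to the electron-withdrawing allylic chloride reacts far more slowly; no stereocenter is formed.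

**Step 2**
Reactants: 2 (2E)-1-chloro-7-fluoro-3,7-dimethyloct-2-ene; 3 trimethyl(prop-1-yn-1-yl)silane
Product: 6 (5E)-10-fluoro-6,10-dimethylundec-5-en-1-yne, via lithiated silylpropyne 4 (not isolated), via silylalkyne 5 (not isolated)
Conditions: 3, n-BuLi, THF, −78 → −20 °C; add 2, −78 → 0 °C; then MeOH, K2CO3 (cat.), 25 °C
Reagents that add atoms: none
Why: Corey-type three-carbon homologation, in which the propargylic lithium reagent displaces the primary allylic chloride by SN2 with the E geometry kept, the tertiary C–F bond is inert to the organolithium at low temperature, and base-catalysed methanolysis removes the alkynyl silyl group.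

**Step 3**
Reactants: 6 (5E)-10-fluoro-6,10-dimethylundec-5-en-1-yne
Product: 8 (3Z,7E)-12-fluoro-8,12-dimethyl-4-[(trimethylsilyl)methyl]trideca-3,7-dien-1-ol, via alkenylcopper 7 (not isolated)
Conditions: Me3SiCH2MgCl, CuBr·SMe2, Et2O/Me2S, −40 °C; 6, −25 °C, 24 h; then LiC≡C(CH2)2CH3, HMPA, oxirane, −40 → −10 °C; aq. NH4Cl
Reagents that add atoms: (trimethylsilyl)methylmagnesium chloride C[Si](C)(C)C[Mg]Cl; oxirane C1CO1
Why: Normant syn-carbocupration adds Me3SiCH2 to the internal and copper to the terminal alkyne carbon on the same face, and the derived alkenyl cuprate opens oxirane with retention, so CH2SiMe3 and the new hydroxyethyl arm end cis (C7 and C11 trans, the geometry of a natural E-polyprenyl chain).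

**Step 4**
Reactants: 8 (3Z,7E)-12-fluoro-8,12-dimethyl-4-[(trimethylsilyl)methyl]trideca-3,7-dien-1-ol
Product: 9 (3Z,7E)-1-bromo-12-fluoro-8,12-dimethyl-4-[(trimethylsilyl)methyl]trideca-3,7-diene
Conditions: CBr4, PPh3, CH2Cl2, 0 °C
Reagents that add atoms: tetrabromomethane BrC(Br)(Br)Br
Why: Appel bromination of the primary alcohol runs under neutral conditions without free halogen or acid, which spares the allylsilane and the tertiary fluoride.

**Step 5**
Reactants: 10 prop-2-yn-1-ol
Product: 11 prop-2-yn-1-yl 2-methylpropanoate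
Conditions: i-PrCOCl, Et3N, DMAP (cat.), CH2Cl2, 0 °C
Reagents that add atoms: 2-methylpropanoyl chloride CC(C)C(Cl)=O
Why: DMAP-catalysed O-acylation of a primary alcohol, done before any C–C bond formation so that a free γ-hydroxy-(Z)-enoate, which would lactonise to the butenolide, is never formed.

**Step 6**
Reactants: 11 prop-2-yn-1-yl 2-methylpropanoate
Product: 14 tri(propan-2-yl)silyl 4-(2-methylpropanoyloxy)but-2-ynoate, via lithium acetylide 12 (not isolated), via lithium carboxylate 13 (not isolated)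
Conditions: LiN(i-Pr)2 (1.0 equiv), THF, −78 °C; CO2; then i-Pr3SiCl, DMF, −78 → 25 °C
Reagents that add atoms: carbon dioxide O=C=O; chlorotri(propan-2-yl)silane CC(C)[Si](Cl)(C(C)C)C(C)C
Why: the acetylenic C–H is far more acidic than the ester α-C–H, so one equivalent of amide base gives the acetylide, which is carboxylated and O-silylated in the same flask to a bulky silyl ester that survives chromatography and organocopper chemistry and is later cleaved by fluoride without touching the isobutyrate.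

**Step 7**
Reactants: 9 (3Z,7E)-1-bromo-12-fluoro-8,12-dimethyl-4-[(trimethylsilyl)methyl]trideca-3,7-diene; 14 tri(propan-2-yl)silyl 4-(2-methylpropanoyloxy)but-2-ynoate
Product: 18 tri(propan-2-yl)silyl (2Z,6Z,10E)-15-fluoro-11,15-dimethyl-3-[(2-methylpropanoyloxy)methyl]-7-[(trimethylsilyl)methyl]hexadeca-2,6,10-trienoate, via Grignard reagent 15 (not isolated), via alkylcopper 16 (not isolated), via cuprio adduct 17 (not isolated)
Conditions: 9, Mg, THF, 35 °C; CuBr·SMe2, THF/Me2S, −78 °C; 14, −78 °C, 1 h; AcOH, −78 °C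
Reagents that add atoms: none
Why: conjugate syn-carbocupration of the ynoate by the alkylcopper reagent and protonation of the alkenylcopper at −78 °C with retention put C12 trans and CH2O cis to the carboxyl carbon (13Z), and at this temperature 1,4-addition to the activated triple bond outruns SN2′ displacement of the poor isobutyrate leaving group.

**Step 8**
Reactants: 18 tri(propan-2-yl)silyl (2Z,6Z,10E)-15-fluoro-11,15-dimethyl-3-[(2-methylpropanoyloxy)methyl]-7-[(trimethylsilyl)methyl]hexadeca-2,6,10-trienoate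
Product: 20 (2Z)-3-[(2-methylpropanoyloxy)methyl]-5-[(1R,4aR,8aR)-5,5,8a-trimethyl-2-methylidenedecahydronaphthalen-1-yl]pent-2-enoic acid (target), via bicyclic silyl ester 19 (not isolated)
Conditions: N-trimethylsilyl imidodiphosphorimidate (IDPi, built from two 3,3′-diaryl-BINOL units, N-SO2CF3; 5 mol%), (2-methylallyl)SiMe3 (15 mol%), CH2Cl2, −78 → −40 °C; then Et3N·3HF, THF, 0 → 25 °C
Reagents that add atoms: none
Why: Proposed new method: the N-silyl IDPi (a chiral silylium ion pair) takes fluoride from the tertiary C–F bond (strong Si–F bond) and so makes, without free acid, the C4 cation that the cyclase makes by protonation; held as a contact ion pair in the confined chiral anion it closes ring A then ring B through a chair–chair fold (the E C5=C10 alkene gives the trans ring fusion, the allylsilane geometry puts the C9 chain equatorial, the anion chooses the fold that gives 5R,9R,10R), the C8 cation gives SiMe3 back to the anion to leave only the 8(17)-alkene and regenerate the catalyst, the small excess of methallylsilane traps any stray proton before it can protodesilylate the substrate, and fluoride then cleaves the silyl ester; the closest known reactions are IDPi-catalysed protonative polyene cyclisation of homofarnesol, IDPi-silylium Hosomi–Sakurai catalysis, Lewis-acid allylation of tertiary alkyl fluorides by allylsilanes and epoxide-initiated allylsilane-terminated bicyclisations.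

**Compound list**

1 | geranyl chloride, (2E)-1-chloro-3,7-dimethylocta-2,6-diene | CC(C)=CCC/C(C)=C/CCl | starting material
2 | (2E)-1-chloro-7-fluoro-3,7-dimethyloct-2-ene | CC(C)(F)CCC/C(C)=C/CCl | intermediate
3 | trimethyl(prop-1-yn-1-yl)silane | CC#C[Si](C)(C)C | starting material
4 | 3-lithio-1-(trimethylsilyl)prop-1-yne | [Li]CC#C[Si](C)(C)C | intermediate
5 | [(5E)-10-fluoro-6,10-dimethylundec-5-en-1-yn-1-yl]trimethylsilane | CC(C)(F)CCC/C(C)=C/CCC#C[Si](C)(C)C | intermediate
6 | (5E)-10-fluoro-6,10-dimethylundec-5-en-1-yne | CC(C)(F)CCC/C(C)=C/CCC#C | intermediate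
7 | [(1Z,5E)-10-fluoro-6,10-dimethyl-2-[(trimethylsilyl)methyl]undeca-1,5-dien-1-yl]copper | CC(C)(F)CCC/C(C)=C/CC/C(C[Si](C)(C)C)=C/[Cu] | intermediate
8 | (3Z,7E)-12-fluoro-8,12-dimethyl-4-[(trimethylsilyl)methyl]trideca-3,7-dien-1-ol | CC(C)(F)CCC/C(C)=C/CC/C(C[Si](C)(C)C)=C/CCO | intermediate
9 | (3Z,7E)-1-bromo-12-fluoro-8,12-dimethyl-4-[(trimethylsilyl)methyl]trideca-3,7-diene | CC(C)(F)CCC/C(C)=C/CC/C(C[Si](C)(C)C)=C/CCBr | intermediate
10 | prop-2-yn-1-ol | C#CCO | starting material
11 | prop-2-yn-1-yl 2-methylpropanoate | CC(C)C(=O)OCC#C | intermediate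
12 | [3-(2-methylpropanoyloxy)prop-1-yn-1-yl]lithium | CC(C)C(=O)OCC#C[Li] | intermediate
13 | lithium 4-(2-methylpropanoyloxy)but-2-ynoate | CC(C)C(=O)OCC#CC(=O)[O-].[Li+] | intermediate
14 | tri(propan-2-yl)silyl 4-(2-methylpropanoyloxy)but-2-ynoate | CC(C)C(=O)OCC#CC(=O)O[Si](C(C)C)(C(C)C)C(C)C | intermediate
15 | bromo[(3Z,7E)-12-fluoro-8,12-dimethyl-4-[(trimethylsilyl)methyl]trideca-3,7-dien-1-yl]magnesium | CC(C)(F)CCC/C(C)=C/CC/C(C[Si](C)(C)C)=C/CC[Mg]Br | intermediate
16 | [(3Z,7E)-12-fluoro-8,12-dimethyl-4-[(trimethylsilyl)methyl]trideca-3,7-dien-1-yl]copper | CC(C)(F)CCC/C(C)=C/CC/C(C[Si](C)(C)C)=C/CC[Cu] | intermediate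
17 | tri(propan-2-yl)silyl (2E,6Z,10E)-2-cuprio-15-fluoro-11,15-dimethyl-3-[(2-methylpropanoyloxy)methyl]-7-[(trimethylsilyl)methyl]hexadeca-2,6,10-trienoate | CC(C)(F)CCC/C(C)=C/CC/C(C[Si](C)(C)C)=C/CC/C(COC(=O)C(C)C)=C(\[Cu])C(=O)O[Si](C(C)C)(C(C)C)C(C)C | intermediate
18 | tri(propan-2-yl)silyl (2Z,6Z,10E)-15-fluoro-11,15-dimethyl-3-[(2-methylpropanoyloxy)methyl]-7-[(trimethylsilyl)methyl]hexadeca-2,6,10-trienoate | CC(C)(F)CCC/C(C)=C/CC/C(C[Si](C)(C)C)=C/CC/C(COC(=O)C(C)C)=C/C(=O)O[Si](C(C)C)(C(C)C)C(C)C | intermediate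
19 | tri(propan-2-yl)silyl (2Z)-3-[(2-methylpropanoyloxy)methyl]-5-[(1R,4aR,8aR)-5,5,8a-trimethyl-2-methylidenedecahydronaphthalen-1-yl]pent-2-enoate | C=C1CC[C@@H]2C(C)(C)CCC[C@@]2(C)[C@@H]1CC/C(=C/C(=O)O[Si](C(C)C)(C(C)C)C(C)C)COC(=O)C(C)C | intermediate
20 | (2Z)-3-[(2-methylpropanoyloxy)methyl]-5-[(1R,4aR,8aR)-5,5,8a-trimethyl-2-methylidenedecahydronaphthalen-1-yl]pent-2-enoic acid (16-isobutyryloxy-ent-labda-8(17),13Z-dien-15-oic acid) | C=C1CC[C@@H]2C(C)(C)CCC[C@@]2(C)[C@@H]1CC/C(=C/C(=O)O)COC(=O)C(C)C | target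

**Step count**

Total steps: 8 (steps 5 and 6 make the ynoate branch). Longest linear sequence: 6 (steps 1, 2, 3, 4, 7, 8).

**Steps most likely to fail**

Step 8. The silyl-IDPi may not ionise the C–F bond at a temperature low enough for selectivity, or the ion pair may give low ee. The fallback replaces catalyst control by a removable chiral epoxide; it sets out from 1 and comes back at 19.
- Shi epoxidation of 1 (D-fructose-derived ketone, KHSO5, K2CO3, MeCN/dimethoxymethane, 0 °C; the alkene next to the allylic chloride is deactivated) gives (R)-6,7-epoxygeranyl chloride F1.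
- Alkylation with 4 gives the epoxy silylalkyne F2, and K2CO3/MeOH gives the epoxy enyne F3.
- Carbocupration as in step 3 gives the epoxy alkenylcopper F4 and, with oxirane, the epoxy allylsilane alcohol F5; the hindered trisubstituted epoxide is not opened by organocopper reagents at −25 °C.
- CBr4/PPh3 gives the epoxy bromide F6.
- t-BuLi at −78 °C (milder toward the epoxide than magnesium) gives the epoxy alkyllithium F7, CuBr·SMe2 gives the epoxy alkylcopper F8, and addition to 14 gives the cuprio adduct F9 and, after AcOH, the epoxy trienoate F10.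
- MeAlCl2 (CH2Cl2, −78 °C) opens the epoxide at C4 and drives the same ring A then ring B cascade with allylsilane termination to the 3-hydroxy bicyclic ester F11; the (R)-epoxide fixes 5S,9R,10S through the chair–chair fold.
- The alcohol is removed by Barton–McCombie deoxygenation through the imidazolyl thiocarbonate F12 (1,1′-thiocarbonyldiimidazole, DMAP; then Bu3SnH, AIBN, toluene, 90 °C) to give 19, which is carried on with fluoride as in step 8.

Step 3. Transfer of the α-silylalkyl group from copper to a 1-alkyne may be slow or incomplete. The fallback uses nickel-catalysed ring opening of a dihydrofuran instead of carbocupration; it sets out from 6 and comes back at 8.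
- Deprotonation of 6 (n-BuLi, THF/DMPU) gives the lithium acetylide F13, which opens oxirane to the homopropargylic alcohol F14.
- PdCl2(PhCN)2-catalysed 5-endo cycloisomerisation (Et2O, 25 °C) gives the 5-alkyl-2,3-dihydrofuran F15.
- NiCl2(PPh3)2-catalysed cross-coupling with Me3SiCH2MgCl (THF/toluene, 60 °C; Wenkert–Kocienski reaction) replaces the ring oxygen by CH2SiMe3 with retention, so CH2SiMe3 again ends cis to the hydroxyethyl arm, and gives 8.

Step 1. The two trisubstituted alkenes may not be told apart well enough, and the allylic chloride may suffer in aqueous borohydride. The fallback moves the hydrofluorination onto the acetate and then restores the chloride; it sets out from 1 and comes back at 2.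
- KOAc in DMF gives geranyl acetate F16, the substrate class on which metal-hydride hydrogen-atom-transfer additions are known to pick the distal alkene.
- Hydrofluorination as in step 1 gives the fluoro acetate F17, and K2CO3/MeOH gives the fluoro alcohol F18.
- N-chlorosuccinimide/Me2S (Corey–Kim, −20 °C) gives the chloride 2.

**Further compounds**

F1 | step 8 | (2R)-2-[(3E)-5-chloro-3-methylpent-3-en-1-yl]-3,3-dimethyloxirane | CC1(C)O[C@@H]1CC/C(C)=C/CCl
F2 | step 8 | trimethyl{(5E)-8-[(2R)-3,3-dimethyloxiran-2-yl]-6-methyloct-5-en-1-yn-1-yl}silane | CC1(C)O[C@@H]1CC/C(C)=C/CCC#C[Si](C)(C)C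
F3 | step 8 | (2R)-3,3-dimethyl-2-[(3E)-3-methyloct-3-en-7-yn-1-yl]oxirane | CC1(C)O[C@@H]1CC/C(C)=C/CCC#C
F4 | step 8 | {(1Z,5E)-8-[(2R)-3,3-dimethyloxiran-2-yl]-6-methyl-2-[(trimethylsilyl)methyl]octa-1,5-dien-1-yl}copper | CC1(C)O[C@@H]1CC/C(C)=C/CC/C(C[Si](C)(C)C)=C/[Cu]
F5 | step 8 | (3Z,7E)-10-[(2R)-3,3-dimethyloxiran-2-yl]-8-methyl-4-[(trimethylsilyl)methyl]deca-3,7-dien-1-ol | CC1(C)O[C@@H]1CC/C(C)=C/CC/C(C[Si](C)(C)C)=C/CCO
F6 | step 8 | (2R)-2-[(3E,7Z)-10-bromo-3-methyl-7-[(trimethylsilyl)methyl]deca-3,7-dien-1-yl]-3,3-dimethyloxirane | CC1(C)O[C@@H]1CC/C(C)=C/CC/C(C[Si](C)(C)C)=C/CCBr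
F7 | step 8 | {(3Z,7E)-10-[(2R)-3,3-dimethyloxiran-2-yl]-8-methyl-4-[(trimethylsilyl)methyl]deca-3,7-dien-1-yl}lithium | CC1(C)O[C@@H]1CC/C(C)=C/CC/C(C[Si](C)(C)C)=C/CC[Li]
F8 | step 8 | {(3Z,7E)-10-[(2R)-3,3-dimethyloxiran-2-yl]-8-methyl-4-[(trimethylsilyl)methyl]deca-3,7-dien-1-yl}copper | CC1(C)O[C@@H]1CC/C(C)=C/CC/C(C[Si](C)(C)C)=C/CC[Cu]
F9 | step 8 | tri(propan-2-yl)silyl (2E,6Z,10E)-2-cuprio-13-[(2R)-3,3-dimethyloxiran-2-yl]-11-methyl-3-[(2-methylpropanoyloxy)methyl]-7-[(trimethylsilyl)methyl]trideca-2,6,10-trienoate | CC1(C)O[C@@H]1CC/C(C)=C/CC/C(C[Si](C)(C)C)=C/CC/C(COC(=O)C(C)C)=C(\[Cu])C(=O)O[Si](C(C)C)(C(C)C)C(C)C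
F10 | step 8 | tri(propan-2-yl)silyl (2Z,6Z,10E)-13-[(2R)-3,3-dimethyloxiran-2-yl]-11-methyl-3-[(2-methylpropanoyloxy)methyl]-7-[(trimethylsilyl)methyl]trideca-2,6,10-trienoate | CC1(C)O[C@@H]1CC/C(C)=C/CC/C(C[Si](C)(C)C)=C/CC/C(COC(=O)C(C)C)=C/C(=O)O[Si](C(C)C)(C(C)C)C(C)C
F11 | step 8 | tri(propan-2-yl)silyl (2Z)-5-[(1R,4aS,6R,8aS)-6-hydroxy-5,5,8a-trimethyl-2-methylidenedecahydronaphthalen-1-yl]-3-[(2-methylpropanoyloxy)methyl]pent-2-enoate | C=C1CC[C@@H]2C(C)(C)[C@H](O)CC[C@@]2(C)[C@@H]1CC/C(=C/C(=O)O[Si](C(C)C)(C(C)C)C(C)C)COC(=O)C(C)C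
F12 | step 8 | tri(propan-2-yl)silyl (2Z)-5-[(1R,4aS,6R,8aS)-6-(1H-imidazole-1-carbothioyloxy)-5,5,8a-trimethyl-2-methylidenedecahydronaphthalen-1-yl]-3-[(2-methylpropanoyloxy)methyl]pent-2-enoate | C=C1CC[C@@H]2C(C)(C)[C@H](OC(=S)n3ccnc3)CC[C@@]2(C)[C@@H]1CC/C(=C/C(=O)O[Si](C(C)C)(C(C)C)C(C)C)COC(=O)C(C)C
F13 | step 3 | [(5E)-10-fluoro-6,10-dimethylundec-5-en-1-yn-1-yl]lithium | CC(C)(F)CCC/C(C)=C/CCC#C[Li]
F14 | step 3 | (7E)-12-fluoro-8,12-dimethyltridec-7-en-3-yn-1-ol | CC(C)(F)CCC/C(C)=C/CCC#CCCO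
F15 | step 3 | 5-[(3E)-8-fluoro-4,8-dimethylnon-3-en-1-yl]-2,3-dihydrofuran | CC(C)(F)CCC/C(C)=C/CCC1=CCCO1
F16 | step 1 | (2E)-3,7-dimethylocta-2,6-dien-1-yl acetate | CC(C)=CCC/C(C)=C/COC(C)=O
F17 | step 1 | (2E)-7-fluoro-3,7-dimethyloct-2-en-1-yl acetate | CC(C)(F)CCC/C(C)=C/COC(C)=O
F18 | step 1 | (2E)-7-fluoro-3,7-dimethyloct-2-en-1-ol | CC(C)(F)CCC/C(C)=C/CO
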